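Each 4‑hydroxy‑2‑pyranone ring is opened at two bonds only, C5–C6 and O1–C2. C5 with its methyl is then C4 of a 2‑benzylated methyl 3‑oxopentanoate, and C6 with its ethyl is the carbonyl carbon of a propanoyl donor. One operation on a symmetrical bis(β‑keto ester), hung from a 2,4,6‑trimethoxybenzene core through the two benzylic CH2 groups, acylates both γ‑carbons and lactonises both diketo esters, giving two rings and four skeletal bonds. The precursor comes from a dialdehyde by Knoevenagel condensation and hydrogenation, which avoids ionisation‑prone trimethoxybenzylic halides. The isobutyryl ketone and the free phenols are unveiled afterwards.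

Key step: step 5

Remark on stereochemistry: the target has no stereocentre or other stereogenic element, so it is one achiral compound and no enantiocontrol is required; the α‑carbons of keto esters 7 and 9 epimerise freely and the alkenes of 6 are reduced, so these compounds are written without stereodescriptors.

Step 1
Reactants: 1 phloroglucinol (benzene‑1,3,5‑triol)
Product: 3 2,4,6‑trihydroxybenzene‑1,3‑dicarbaldehyde, via bis(iminium) salt 2 (not isolated)
Conditions: POCl3 (2.2 equiv), DMF (2.4 equiv), 1,4‑dioxane, 0 °C → rt; then H2O, rt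
Reagents that add atoms: N,N‑dimethylformamide, CN(C)C=O; water, O
Why: Vilsmeier–Haack formylation, in which the very electron‑rich triol should take up two chloroiminium ions at ring carbons flanked by hydroxyls, the limited stoichiometry and the two acceptor groups then protecting the third carbon, and water hydrolyses the bis(iminium) salt to the dialdehyde.

Step 2
Reactants: 3 2,4,6‑trihydroxybenzene‑1,3‑dicarbaldehyde
Product: 4 2,4,6‑trimethoxybenzene‑1,3‑dicarbaldehyde
Conditions: Me2SO4 (4 equiv), K2CO3 (5 equiv), acetone, reflux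
Reagents that add atoms: dimethyl sulfate, COS(=O)(=O)OC
Why: Williamson‑type O‑methylation of the phenoxides, where the two formyl groups lower the carbon nucleophilicity of the ring so that the hard electrophile should be taken up at oxygen, and excess reagent at reflux should also alkylate the hydroxyls that are hydrogen‑bonded to the carbonyls.

Step 3
Reactants: 4 2,4,6‑trimethoxybenzene‑1,3‑dicarbaldehyde; 5 methyl 3‑oxopentanoate (2.4 equiv)
Product: 6 dimethyl 2,2'‑[(2,4,6‑trimethoxy‑1,3‑phenylene)dimethanylylidene]bis(3‑oxopentanoate) (E/Z mixture at both alkenes)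
Conditions: piperidine (0.2 equiv), AcOH (0.2 equiv), toluene, reflux, Dean–Stark
Reagents that add atoms: none
Why: Twofold Knoevenagel condensation of the active methylene of 5 with each formyl group under iminium catalysis, driven by azeotropic removal of water, while the two ortho methoxy groups at each arylidene should block Michael addition of a further keto ester.

Step 4
Reactants: 6 dimethyl 2,2'‑[(2,4,6‑trimethoxy‑1,3‑phenylene)dimethanylylidene]bis(3‑oxopentanoate)
Product: 7 dimethyl 2,2'‑[(2,4,6‑trimethoxy‑1,3‑phenylene)bis(methylene)]bis(3‑oxopentanoate) (mixture of epimers at the two α‑carbons)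
Conditions: H2 (1 atm), 10% Pd/C, EtOAc, rt
Reagents that add atoms: none
Why: Heterogeneous catalytic hydrogenation of the electron‑poor alkylidene C=C bonds should leave ketones, esters and aryl ethers untouched, and the two sp3 centres it creates are acidic α‑carbons that equilibrate, so their configuration is neither controlled nor needed.

Step 5
Reactants: 7 dimethyl 2,2'‑[(2,4,6‑trimethoxy‑1,3‑phenylene)bis(methylene)]bis(3‑oxopentanoate); 8 N‑methoxy‑N‑methylpropanamide (2.4 equiv)
Product: 10 3,3'‑[(2,4,6‑trimethoxy‑1,3‑phenylene)bis(methylene)]bis(6‑ethyl‑4‑hydroxy‑5‑methyl‑2H‑pyran‑2‑one), via bis(diketo ester) 9 (not isolated)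
Conditions: LDA (4.4 equiv), THF, −78 → 0 °C; 8, −78 → 0 °C; 1 M HCl; then DBU (3 equiv), toluene, 80 °C; 1 M HCl work‑up
Reagents that add atoms: none
Why: Two equivalents of LDA per arm remove first the C2–H and then a C4–H of each keto ester, and the resulting γ‑carbanions, the most nucleophilic carbons of the tetra‑anion, add to the amide carbonyl of 8; the N‑methoxy group chelates lithium in the tetrahedral adducts, which therefore persist until the acid quench and can neither over‑add nor be protonated by the more acidic diketone product (C5–C6 of both rings, giving 9). DBU then enolises each new ketone and the enol oxygen attacks the methyl ester in a 6‑exo‑trig acyl substitution with loss of methanol (O1–C2), so both rings close in the same mode, by lactonisation, and tautomerise to the 4‑hydroxy‑2‑pyranones. The closest known reaction type is the γ‑acylation of a β‑keto ester dianion by a Weinreb amide (Weinreb ketone synthesis) followed by amine‑base cyclisation of the 3,5‑diketo ester to a 4‑hydroxy‑2‑pyranone. No stereocentre is created, because the labile C2 and C4 centres of 9 all become sp2. The step needs γ‑ over α‑ or O‑acylation, which the dianion secures, and O‑ over C‑cyclisation (Claisen closure to a carbocycle), which the amine base secures because it does not generate the carbanion at the ethyl ketone CH2. It also needs equal reaction in both arms, which the substrate secures by carrying no other C–H acidic towards LDA (no acyl group on the arene, and the ring C–H between two methoxy groups is not lithiated at −78 °C).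

Step 6
Reactants: 10 3,3'‑[(2,4,6‑trimethoxy‑1,3‑phenylene)bis(methylene)]bis(6‑ethyl‑4‑hydroxy‑5‑methyl‑2H‑pyran‑2‑one); 11 2‑methylpropanoyl chloride (isobutyryl chloride, 1.3 equiv)
Product: 12 3,3'‑{[2,4,6‑trimethoxy‑5‑(2‑methylpropanoyl)‑1,3‑phenylene]bis(methylene)}bis(6‑ethyl‑4‑hydroxy‑5‑methyl‑2H‑pyran‑2‑one)
Conditions: AlCl3 (5 equiv), CH2Cl2–MeNO2, 0 °C, short reaction time; 1 M HCl work‑up
Reagents that add atoms: none
Why: Friedel–Crafts acylation, in which the acylium ion can attack only the one unsubstituted ring carbon, activated by three ortho/para methoxy groups, whereas both pyranones have no free ring carbon and their hydroxyls are held as aluminium pyranolates by the excess Lewis acid; the low temperature should limit ether cleavage next to the new ketone, and any such material would converge with 12 in step 7.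

Step 7
Reactants: 12 3,3'‑{[2,4,6‑trimethoxy‑5‑(2‑methylpropanoyl)‑1,3‑phenylene]bis(methylene)}bis(6‑ethyl‑4‑hydroxy‑5‑methyl‑2H‑pyran‑2‑one)
Product: 13 3,3'‑{[2,4,6‑trihydroxy‑5‑(2‑methylpropanoyl)‑1,3‑phenylene]bis(methylene)}bis(6‑ethyl‑4‑hydroxy‑5‑methyl‑2H‑pyran‑2‑one) (target CNP0277086.0)
Conditions: BBr3 (10 equiv), CH2Cl2, −78 °C → rt; then H2O, 0 °C
Reagents that add atoms: none
Why: Lewis acid‑mediated cleavage of aryl methyl ethers with BBr3, where all three methoxy groups lie between two ortho substituents and are twisted out of conjugation, which makes them basic and readily cleaved, two of them with chelation help from the ketone, while the pyranone lactones and the aryl ketone should be inert and hydrolysis releases the three phenols.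

Compound list
1 | phloroglucinol (benzene‑1,3,5‑triol) | Oc1cc(O)cc(O)c1 | starting material
2 | N,N'‑[(2,4,6‑trihydroxy‑1,3‑phenylene)dimethanylylidene]bis(N‑methylmethanaminium) bis(dichlorophosphate) | C[N+](C)=Cc1c(O)cc(O)c(C=[N+](C)C)c1O.[O-]P(=O)(Cl)Cl.[O-]P(=O)(Cl)Cl | intermediate
3 | 2,4,6‑trihydroxybenzene‑1,3‑dicarbaldehyde | O=Cc1c(O)cc(O)c(C=O)c1O | intermediate
4 | 2,4,6‑trimethoxybenzene‑1,3‑dicarbaldehyde | COc1cc(OC)c(C=O)c(OC)c1C=O | intermediate
5 | methyl 3‑oxopentanoate | CCC(=O)CC(=O)OC | starting material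
6 | dimethyl 2,2'‑[(2,4,6‑trimethoxy‑1,3‑phenylene)dimethanylylidene]bis(3‑oxopentanoate), E/Z mixture | COc1cc(OC)c(C=C(C(=O)OC)C(=O)CC)c(OC)c1C=C(C(=O)OC)C(=O)CC | intermediate
7 | dimethyl 2,2'‑[(2,4,6‑trimethoxy‑1,3‑phenylene)bis(methylene)]bis(3‑oxopentanoate), epimer mixture | COc1cc(OC)c(CC(C(=O)OC)C(=O)CC)c(OC)c1CC(C(=O)OC)C(=O)CC | intermediate
8 | N‑methoxy‑N‑methylpropanamide | CCC(=O)N(C)OC | starting material
9 | dimethyl 2,2'‑[(2,4,6‑trimethoxy‑1,3‑phenylene)bis(methylene)]bis(4‑methyl‑3,5‑dioxoheptanoate), stereoisomer mixture | COc1cc(OC)c(CC(C(=O)OC)C(=O)C(C)C(=O)CC)c(OC)c1CC(C(=O)OC)C(=O)C(C)C(=O)CC | intermediate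
10 | 3,3'‑[(2,4,6‑trimethoxy‑1,3‑phenylene)bis(methylene)]bis(6‑ethyl‑4‑hydroxy‑5‑methyl‑2H‑pyran‑2‑one) | CCc1oc(=O)c(Cc2c(OC)cc(OC)c(Cc3c(O)c(C)c(CC)oc3=O)c2OC)c(O)c1C | intermediate
11 | 2‑methylpropanoyl chloride (isobutyryl chloride) | CC(C)C(=O)Cl | starting material
12 | 3,3'‑{[2,4,6‑trimethoxy‑5‑(2‑methylpropanoyl)‑1,3‑phenylene]bis(methylene)}bis(6‑ethyl‑4‑hydroxy‑5‑methyl‑2H‑pyran‑2‑one) | CCc1oc(=O)c(Cc2c(OC)c(Cc3c(O)c(C)c(CC)oc3=O)c(OC)c(C(=O)C(C)C)c2OC)c(O)c1C | intermediate
13 | 3,3'‑{[2,4,6‑trihydroxy‑5‑(2‑methylpropanoyl)‑1,3‑phenylene]bis(methylene)}bis(6‑ethyl‑4‑hydroxy‑5‑methyl‑2H‑pyran‑2‑one) | CCc1oc(=O)c(Cc2c(O)c(Cc3c(O)c(C)c(CC)oc3=O)c(O)c(C(=O)C(C)C)c2O)c(O)c1C | target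

Total step count: 7. Longest linear sequence: 7 steps (1 → 3 → 4 → 6 → 7 → 10 → 12 → 13).

Steps most likely to fail

Step 5. The fourfold deprotonation may stay incomplete or the tetralithio species may aggregate, so that only one arm is acylated. Proton transfer from the α‑CH2 of the amide to the γ‑carbanion may return starting material, and carbon rather than oxygen may close the ring during the base treatment. The fallback sets out from 5, 8 and 4 and comes back at 10. The ring would be built on the monomer: the dianion of 5 (LDA, 2 equiv) is acylated with 8 to give methyl 4‑methyl‑3,5‑dioxoheptanoate F1, which DBU in warm toluene lactonises to 6‑ethyl‑4‑hydroxy‑5‑methyl‑2H‑pyran‑2‑one F2. Two equivalents of F2 are then joined to dialdehyde 4 by organocatalytic reductive Knoevenagel alkylation (L‑proline cat., Hantzsch ester, CH2Cl2–EtOH, rt). The condensation product, 3,3'‑[(2,4,6‑trimethoxy‑1,3‑phenylene)dimethanylylidene]bis(6‑ethyl‑5‑methyl‑2H‑pyran‑2,4(3H)‑dione) F3, is reduced in the flask by hydride transfer and should give 10 directly, so that steps 3 to 5 are bypassed.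

Step 6. The acid chloride may acylate the pyranone hydroxyls instead of the arene, and attack at the carbon flanked by two methoxy groups may be slow. Ipso attack with loss of a pyranylmethyl arm may also compete. The fallback sets out from 10 and comes back at 12. A Houben–Hoesch reaction with isobutyronitrile (ZnCl2, dry HCl, Et2O–CH2Cl2, 0 °C) uses a slim nitrilium electrophile that cannot esterify the pyranone hydroxyls. It should give the ketiminium chloride of 12, 3,3'‑{[5‑(1‑iminio‑2‑methylpropyl)‑2,4,6‑trimethoxy‑1,3‑phenylene]bis(methylene)}bis(6‑ethyl‑4‑hydroxy‑5‑methyl‑2H‑pyran‑2‑one) chloride F4, which is hydrolysed to 12 in warm water.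

Step 7. Acid‑induced scission of the arene–CH2 bonds (retro‑Friedel–Crafts loss of a pyranylmethyl arm) may accompany ether cleavage, or cleavage may stop before all three ethers are gone. The fallback sets out from 1 and 11 and comes back at 13 without any phenol protection. Friedel–Crafts acylation of 1 with 11 (AlCl3, PhNO2–CH2Cl2) gives 1‑(2,4,6‑trihydroxyphenyl)‑2‑methylpropan‑1‑one F5. Its two free ring carbons are then bridged to two equivalents of the pyranone F2 from the step 5 fallback with paraformaldehyde under mild base. F2 condenses with formaldehyde to 6‑ethyl‑5‑methyl‑3‑methylidene‑2H‑pyran‑2,4(3H)‑dione F6, to which the acylphloroglucinol adds in a Michael‑type ring alkylation, twice, to give 13.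

Further compounds
F1 | step 5 | methyl 4‑methyl‑3,5‑dioxoheptanoate | COC(=O)CC(=O)C(C)C(=O)CC
F2 | step 5 | 6‑ethyl‑4‑hydroxy‑5‑methyl‑2H‑pyran‑2‑one | CCc1oc(=O)cc(O)c1C
F3 | step 5 | 3,3'‑[(2,4,6‑trimethoxy‑1,3‑phenylene)dimethanylylidene]bis(6‑ethyl‑5‑methyl‑2H‑pyran‑2,4(3H)‑dione) | COc1cc(OC)c(C=C2C(=O)OC(CC)=C(C)C2=O)c(OC)c1C=C1C(=O)OC(CC)=C(C)C1=O
F4 | step 6 | 3,3'‑{[5‑(1‑iminio‑2‑methylpropyl)‑2,4,6‑trimethoxy‑1,3‑phenylene]bis(methylene)}bis(6‑ethyl‑4‑hydroxy‑5‑methyl‑2H‑pyran‑2‑one) chloride | CCc1oc(=O)c(Cc2c(OC)c(Cc3c(O)c(C)c(CC)oc3=O)c(OC)c(C(=[NH2+])C(C)C)c2OC)c(O)c1C.[Cl-]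
F5 | step 7 | 1‑(2,4,6‑trihydroxyphenyl)‑2‑methylpropan‑1‑one | CC(C)C(=O)c1c(O)cc(O)cc1O
F6 | step 7 | 6‑ethyl‑5‑methyl‑3‑methylidene‑2H‑pyran‑2,4(3H)‑dione | C=C1C(=O)OC(CC)=C(C)C1=O
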